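Rings A (C4a–C8a and C4a''–C8a''), each an acylphloroglucinol hung on C4 or C4'', are read as Claisen-folded 3,5,7-triketo chains. The C2–C3–C3''–C2'' core is therefore carried as an (E,E)-2,3-dibenzylidene-1,4-diketone whose carbonyls each bear a 4-hydroxy-2-pyron-6-ylmethyl arm, a masked triketo ester. Magnesium methoxide opens both pyrones and folds both chains in one operation, forming C4a–C8a and C4a''–C8a'' and both aromatic rings, to give a bis-chalcone. A catalyst-controlled double oxa-Michael closure then builds rings C and C'' with all four stereocentres, and one hydrogenolysis releases the target.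

Key step: step 6

Remark on the target: read from the SMILES, ring C (4-methoxyphenyl side) is 2,3-trans (2R,3S), ring C'' (4-hydroxyphenyl side) is 2,3-cis (2''R,3''R), and C2 and C2'' have the same sense.

Remark on the precursor design: the phenol travels as a benzyl ether, so no acid or base is needed once the cis ring exists. The anisyl ring travels with two bromine atoms ortho to OMe, which make its enone the better acceptor and so fix which ring C closes first. Benzyl and both bromines leave together in the last step. 4-(Benzyloxy)benzaldehyde and 3,5-dibromo-4-methoxybenzaldehyde are taken as catalogue compounds.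

Step 1
Reactants: 1 dimethyl succinate; 2 3,5-dibromo-4-methoxybenzaldehyde
Product: 3 (E)-4-(3,5-dibromo-4-methoxyphenyl)-3-(methoxycarbonyl)but-3-enoic acid
Conditions: NaOMe (2.2 equiv), MeOH, reflux; then 1 M HCl
Reagents that add atoms: none
Why: Stobbe condensation: the succinate enolate adds to the aldehyde, the alkoxide lactonises onto the remote ester and E1cB opening of the paraconate gives the (E)-benzylidene half-ester with the ester left on the alkene carbon.

Step 2
Reactants: 3 (E)-4-(3,5-dibromo-4-methoxyphenyl)-3-(methoxycarbonyl)but-3-enoic acid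
Product: 4 dimethyl (E)-2-(3,5-dibromo-4-methoxybenzylidene)succinate
Conditions: MeOH, H2SO4 (cat.), reflux
Reagents that add atoms: methanol, CO
Why: Fischer esterification of the unconjugated acid; nothing acid-sensitive is present and the aryl-conjugated alkene keeps its place and geometry.

Step 3
Reactants: 4 dimethyl (E)-2-(3,5-dibromo-4-methoxybenzylidene)succinate; 5 4-(benzyloxy)benzaldehyde
Product: 6 (2E,3E)-3-[4-(benzyloxy)benzylidene]-2-(3,5-dibromo-4-methoxybenzylidene)succinic acid 4-methyl ester (free acid on the carbon that carries the dibromoanisylidene group)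
Conditions: NaOMe (2.5 equiv), MeOH, reflux; then 1 M HCl
Reagents that add atoms: none
Why: Second Stobbe condensation at the remaining methylene; lactonisation onto the conjugated ester and E1cB opening leave that carboxyl as the acid and give the diene with each aryl group trans to its geminal carboxyl carbon (E,E), the usual outcome for dibenzylidenesuccinates.

Step 4
Reactants: 6 (2E,3E)-3-[4-(benzyloxy)benzylidene]-2-(3,5-dibromo-4-methoxybenzylidene)succinic acid 4-methyl ester
Product: 7 dimethyl (2E,3E)-2-[4-(benzyloxy)benzylidene]-3-(3,5-dibromo-4-methoxybenzylidene)succinate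
Conditions: MeI, K2CO3, DMF, rt
Reagents that add atoms: iodomethane, CI
Why: SN2 O-methylation of the carboxylate under mild base, which leaves the diene geometry, the benzyl ether and the aryl bromides untouched.

Step 5
Reactants: 7 dimethyl (2E,3E)-2-[4-(benzyloxy)benzylidene]-3-(3,5-dibromo-4-methoxybenzylidene)succinate; 8 4-hydroxy-6-methyl-2H-pyran-2-one (triacetic acid lactone)
Product: 9 (3E,4E)-3-[4-(benzyloxy)benzylidene]-4-(3,5-dibromo-4-methoxybenzylidene)-1,6-bis(4-hydroxy-2-oxo-2H-pyran-6-yl)hexane-2,5-dione
Conditions: 8 (5 equiv), LiN(iPr)2 (10 equiv), THF/DMPU, −78 °C; then 7, −78 to −20 °C; then AcOH, 1 M HCl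
Reagents that add atoms: none
Why: Claisen-type C-acylation of the dilithio dianion of 8 at its 6-methyl carbon by each ester group; the excess dianion absorbs the acidic proton of every new 1,3-dicarbonyl link, and low temperature favours carbonyl attack over conjugate attack on the twisted, α-branched diene esters.

Step 6
Reactants: 9 (3E,4E)-3-[4-(benzyloxy)benzylidene]-4-(3,5-dibromo-4-methoxybenzylidene)-1,6-bis(4-hydroxy-2-oxo-2H-pyran-6-yl)hexane-2,5-dione
Product: 11 (2E,3E)-2-[4-(benzyloxy)benzylidene]-3-(3,5-dibromo-4-methoxybenzylidene)-1,4-bis(2,4,6-trihydroxyphenyl)butane-1,4-dione, via open-chain bis(triketo ester) 10 (not isolated)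
Conditions: Mg(OMe)2 (12 equiv), MeOH, reflux, argon; then poured into ice-cold 1 M HCl
Reagents that add atoms: none
Why: Methoxide, delivered on magnesium, opens each pyrone at its lactone carbonyl to the magnesium chelate of a methyl 3,5,7-trioxoalkanoate (10); the chelated carbanion on the carbon next to the C4 (or C4'') ketone then adds to the ester carbonyl, methoxide leaves, and the resulting cyclohexanetrione enolises three times to the arene. The closest known reaction is the magnesium-methoxide Claisen cyclisation of 6-(2-oxoalkyl)-4-hydroxy-2-pyrones and of open-chain 3,5,7-triketo esters to acylphloroglucinols, here run at both ends of one molecule. Each ring A closes in the 6-exo-trig (Dieckmann) mode, giving C4a–C8a and C4a''–C8a''. No stereocentre is created and the E,E-diene is not touched. The step needs Claisen folding instead of the aldol folding that leads to resorcylates: the magnesium chelate of the tricarbonyl array holds the ester as the acceptor, C3 and C3'' carry no hydrogen so each C4 ketone can enolise only into its chain, and the product ring is symmetrical so no regiochemical choice arises. The enones must also survive: as magnesium phenolate chelates in a twisted, α-branched diene they are poor acceptors for methoxide or for their own phenolates, and the cold acid quench avoids the near-neutral window in which chalcones close.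

Step 7
Reactants: 11 (2E,3E)-2-[4-(benzyloxy)benzylidene]-3-(3,5-dibromo-4-methoxybenzylidene)-1,4-bis(2,4,6-trihydroxyphenyl)butane-1,4-dione
Product: 13 (2R,3S,2''R,3''R)-2''-[4-(benzyloxy)phenyl]-2-(3,5-dibromo-4-methoxyphenyl)-5,5'',7,7''-tetrahydroxy-3,3''-bichroman-4,4''-dione (ring C 2,3-trans; ring C'' 2,3-cis), via mono-closed 2,3-trans flavanone 12 (not isolated)
Conditions: N-[3,5-bis(trifluoromethyl)phenyl]thiourea of 9-amino-9-deoxy-epi-quinine or 9-amino-9-deoxy-epi-quinidine (20 mol%; the pseudo-enantiomer is chosen for the enone face that gives 2R), toluene/THF 3:1, −20 °C, stopped when 12 is consumed; AcOH quench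
Reagents that add atoms: none
Why: Proposed new method: the catalyst's quinuclidine takes the proton of an ortho-phenol while the thiourea binds the C4 carbonyl, and the phenolate adds to C2 in a 6-endo-trig oxa-Michael step on one enone face; the same catalyst then closes ring C'' with the same sense, so C2 and C2'' should both be set as R (sense to be confirmed on 12). The enone bearing the dibromoanisyl group is the better acceptor and should close first; in 12 the C3–H is α to the ketone and allylic, so it should equilibrate through the dienolate to the 2,3-trans ring (3S). The second enolate should be protonated at C3'' anti to the pseudo-axial C2'' aryl group, giving the 2'',3''-cis ring (3''R), whose C3''–H is no longer allylic and should withstand the weak amine at −20 °C. Closest known reactions: cinchona-thiourea-catalysed enantioselective closure of 2'-hydroxychalcones to flavanones, and base-mediated closure of α-substituted 2'-hydroxychalcones to 3-substituted flavanones; a catalyst-controlled twofold closure to a trans/cis 3,3''-biflavanone has not been shown.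

Step 8
Reactants: 13 (2R,3S,2''R,3''R)-2''-[4-(benzyloxy)phenyl]-2-(3,5-dibromo-4-methoxyphenyl)-5,5'',7,7''-tetrahydroxy-3,3''-bichroman-4,4''-dione
Product: 14 sikokianin B, (2R,3S,2''R,3''R)-5,5'',7,7''-tetrahydroxy-2''-(4-hydroxyphenyl)-2-(4-methoxyphenyl)-3,3''-bichroman-4,4''-dione
Conditions: H2 (1 atm), 10% Pd/C, NaOAc (3 equiv), AcOH (5 equiv), EtOAc/MeOH 1:1, rt
Reagents that add atoms: none
Why: Palladium-catalysed hydrogenolysis cleaves the benzyl ether and both aryl C–Br bonds in an acetate buffer, conditions that should neither enolise the C4'' ketone (C3'' epimerisation) nor open a pyranone ring (C2 or C2'' epimerisation).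

Compound list
1 | dimethyl succinate | COC(=O)CCC(=O)OC | starting material
2 | 3,5-dibromo-4-methoxybenzaldehyde | COc1c(Br)cc(C=O)cc1Br | starting material
3 | (E)-4-(3,5-dibromo-4-methoxyphenyl)-3-(methoxycarbonyl)but-3-enoic acid | COc1c(Br)cc(/C=C(/C(=O)OC)\CC(=O)O)cc1Br | intermediate
4 | dimethyl (E)-2-(3,5-dibromo-4-methoxybenzylidene)succinate | COc1c(Br)cc(/C=C(/C(=O)OC)\CC(=O)OC)cc1Br | intermediate
5 | 4-(benzyloxy)benzaldehyde | O=Cc1ccc(OCc2ccccc2)cc1 | starting material
6 | (2E,3E)-3-[4-(benzyloxy)benzylidene]-2-(3,5-dibromo-4-methoxybenzylidene)succinic acid 4-methyl ester | COc1c(Br)cc(/C=C(/C(=O)O)\C(=C/c2ccc(OCc3ccccc3)cc2)\C(=O)OC)cc1Br | intermediate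
7 | dimethyl (2E,3E)-2-[4-(benzyloxy)benzylidene]-3-(3,5-dibromo-4-methoxybenzylidene)succinate | COc1c(Br)cc(/C=C(/C(=O)OC)\C(=C/c2ccc(OCc3ccccc3)cc2)\C(=O)OC)cc1Br | intermediate
8 | 4-hydroxy-6-methyl-2H-pyran-2-one (triacetic acid lactone) | CC1=CC(O)=CC(=O)O1 | starting material
9 | (3E,4E)-3-[4-(benzyloxy)benzylidene]-4-(3,5-dibromo-4-methoxybenzylidene)-1,6-bis(4-hydroxy-2-oxo-2H-pyran-6-yl)hexane-2,5-dione | COc1c(Br)cc(/C=C(/C(=O)CC2=CC(O)=CC(=O)O2)\C(=C/c2ccc(OCc3ccccc3)cc2)\C(=O)CC2=CC(O)=CC(=O)O2)cc1Br | intermediate
10 | dimethyl (8E,9E)-8-[4-(benzyloxy)benzylidene]-9-(3,5-dibromo-4-methoxybenzylidene)-3,5,7,10,12,14-hexaoxohexadecanedioate (formed as its magnesium chelate) | COc1c(Br)cc(/C=C(/C(=O)CC(=O)CC(=O)CC(=O)OC)\C(=C/c2ccc(OCc3ccccc3)cc2)\C(=O)CC(=O)CC(=O)CC(=O)OC)cc1Br | intermediate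
11 | (2E,3E)-2-[4-(benzyloxy)benzylidene]-3-(3,5-dibromo-4-methoxybenzylidene)-1,4-bis(2,4,6-trihydroxyphenyl)butane-1,4-dione | COc1c(Br)cc(/C=C(/C(=O)c2c(O)cc(O)cc2O)\C(=C/c2ccc(OCc3ccccc3)cc2)\C(=O)c2c(O)cc(O)cc2O)cc1Br | intermediate
12 | (2R,3S)-3-{(E)-2-[4-(benzyloxy)phenyl]-1-(2,4,6-trihydroxybenzoyl)ethenyl}-2-(3,5-dibromo-4-methoxyphenyl)-5,7-dihydroxychroman-4-one | COc1c(Br)cc([C@@H]2Oc3cc(O)cc(O)c3C(=O)[C@H]2/C(=C\c2ccc(OCc3ccccc3)cc2)C(=O)c2c(O)cc(O)cc2O)cc1Br | intermediate
13 | (2R,3S,2''R,3''R)-2''-[4-(benzyloxy)phenyl]-2-(3,5-dibromo-4-methoxyphenyl)-5,5'',7,7''-tetrahydroxy-3,3''-bichroman-4,4''-dione | COc1c(Br)cc([C@@H]2Oc3cc(O)cc(O)c3C(=O)[C@H]2[C@H]2C(=O)c3c(O)cc(O)cc3O[C@H]2c2ccc(OCc3ccccc3)cc2)cc1Br | intermediate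
14 | sikokianin B, (2R,3S,2''R,3''R)-5,5'',7,7''-tetrahydroxy-2''-(4-hydroxyphenyl)-2-(4-methoxyphenyl)-3,3''-bichroman-4,4''-dione | COc1ccc([C@@H]2Oc3cc(O)cc(O)c3C(=O)[C@H]2[C@H]2C(=O)c3c(O)cc(O)cc3O[C@H]2c2ccc(O)cc2)cc1 | target

Total step count: 8. Longest linear sequence: 8 steps (1 → 3 → 4 → 6 → 7 → 9 → 11 → 13 → 14).

Steps most likely to fail

Step 7 (proposed new method).
- What may go wrong: the catalyst may not impose the same facial sense at C2 and C2'' on a polyphenolic, α-branched bis-enone. The first-closed ring may fail to equilibrate at C3 before the second closure, or the second ring may epimerise at C3'' after closure. Closure in the reverse order would put the trans ring on the wrong aryl side. Reprotonation of the dienolate of 12 at C2'' would divert material to a 3-ylidene isomer.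
- Fallback, known chemistry: it sets out from 11. Et3N (0.2 equiv) in CH2Cl2/MeOH at 0 °C to rt closes both rings by the ordinary base-mediated chalcone-to-flavanone isomerisation without facial control, giving the stereoisomer mixture of the protected biflavanone F1. The (2R*,3S*,2''R*,3''R*) racemate is isolated on silica, its relative configuration being assigned from the H2–H3 couplings of each ring. It is then resolved by preparative HPLC on an amylose tris(3,5-dimethylphenylcarbamate) phase. This returns to the route at 13.

Step 6 (key step).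
- What may go wrong: at the temperature needed to open both pyronate rings, methoxide may cleave the 1,3-dicarbonyl links (retro-Claisen), one arm may stall half-folded, or the new phenolates may close rings C prematurely and without stereocontrol.
- Fallback: it sets out from 7 and 8. Methanolysis of 8 with Mg(OMe)2 in MeOH gives methyl 3,5-dioxohexanoate F2. Its trilithio derivative (LiN(iPr)2, 3 equiv, THF, −78 to 0 °C) is acylated at the terminal methyl carbon by both ester groups of 7, which gives the open-chain bis(triketo ester) 10 as an isolated compound. 10 is folded with Mg(OMe)2 in MeOH at room temperature, where no pyrone has to be opened. This returns to the route at 11.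

Step 5.
- What may go wrong: conjugate addition of the dianion to the benzylidene esters, and quenching of the dianion by the acidic mono-acylated product so that the second ester is left unreacted.
- Fallback: it sets out from 7. MeNH(OMe)·HCl and AlMe3 in CH2Cl2 convert both esters into the bis(N-methoxy-N-methylamide) F3. The dianion of 8 (2.5 equiv, THF, −78 °C) adds to give chelated tetrahedral adducts that collapse only on acidic work-up, so no acidic ketone is present in the flask and carbonyl addition is favoured. This returns to the route at 9.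

Further compounds
F1 | step 7 | 2''-[4-(benzyloxy)phenyl]-2-(3,5-dibromo-4-methoxyphenyl)-5,5'',7,7''-tetrahydroxy-3,3''-bichroman-4,4''-dione, mixture of racemic diastereomers | COc1c(Br)cc(C2Oc3cc(O)cc(O)c3C(=O)C2C2C(=O)c3c(O)cc(O)cc3OC2c2ccc(OCc3ccccc3)cc2)cc1Br
F2 | step 6 | methyl 3,5-dioxohexanoate | CC(=O)CC(=O)CC(=O)OC
F3 | step 5 | (2E,3E)-2-[4-(benzyloxy)benzylidene]-3-(3,5-dibromo-4-methoxybenzylidene)-N1,N4-dimethoxy-N1,N4-dimethylsuccinamide | COc1c(Br)cc(/C=C(/C(=O)N(C)OC)\C(=C/c2ccc(OCc3ccccc3)cc2)\C(=O)N(C)OC)cc1Br
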